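**Plan**
1. Retrosynthesis: the target is a C2-symmetric dimer, so the first cut is the C8–C8' biaryl bond; each half is then cut at O1–C2/C2–C3 of ring C (C2 comes from DMF) and at the C4–C4a aryl ketone bond.
2. Enabling feature: C8 is the only C–H carbon of ring A, para to O5 and ortho to O7 and O1 (on C8a). The 5-OMe peri to the C4 carbonyl is the one ether that can be removed selectively, so a single free 5-OH directs a dehydrogenative homo-coupling to C8.
3. Forward: ring A (3,4,5-trimethoxyphenol) is acylated with the ring B arylacetic acid and ring C is closed in the same pot; 5-O-demethylation; anodic dimerisation at C8; cleavage of the six remaining methyl ethers.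
4. Stereochemistry: there is no stereocentre; the 8,8' axis with four ortho substituents is formed without control.

Key step: step 3

Assumption: the target SMILES defines no configuration for the 8,8' axis, so the biaryl is made as the racemate and no atroposelective step is planned.

**Step 1**
Reactants: 1 3,4,5-trimethoxyphenol; 2 4-methoxyphenylacetic acid
Product: 4 5,6,7-trimethoxy-3-(4-methoxyphenyl)-4H-chromen-4-one, via deoxybenzoin 3 (not isolated)
Conditions: BF3·OEt2 (neat, as solvent), 85 °C; then DMF, MsCl, 70 °C; aq. NaOAc work-up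
Reagents that add atoms: DMF (N,N-dimethylformamide), SMILES CN(C)C=O
Why: Friedel–Crafts C-acylation ortho to the phenol OH (the two ortho positions of 1 are equivalent) gives the deoxybenzoin, whose methylene carbon is then formylated by the Vilsmeier-type iminium salt from DMF/MsCl and closes onto the ortho phenol with loss of dimethylamine (one-pot deoxybenzoin isoflavone synthesis); no stereocentre is formed.

**Step 2**
Reactants: 4 5,6,7-trimethoxy-3-(4-methoxyphenyl)-4H-chromen-4-one
Product: 5 5-hydroxy-6,7-dimethoxy-3-(4-methoxyphenyl)-4H-chromen-4-one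
Conditions: BCl3 (1.5 equiv), CH2Cl2, −78 to 0 °C; then aq. HCl
Reagents that add atoms: none
Why: Chelation-controlled Lewis acid ether cleavage: BCl3 is held between the C4 carbonyl and the peri 5-OMe in a six-membered chelate and should cleave only this ether at low temperature, leaving 6-OMe, 7-OMe and 4'-OMe.

**Step 3**
Reactants: 5 5-hydroxy-6,7-dimethoxy-3-(4-methoxyphenyl)-4H-chromen-4-one (two molecules)
Product: 6 5,5'-dihydroxy-6,6',7,7'-tetramethoxy-3,3'-bis(4-methoxyphenyl)-4H,4'H-[8,8'-bichromene]-4,4'-dione
Conditions: undivided cell, boron-doped diamond (BDD) anode, Pt cathode, constant current 5 mA cm−2, about 1 F per mole of 5; Bu3MeN O3SOMe (0.1 M), 1,1,1,3,3,3-hexafluoropropan-2-ol (HFIP), 50 °C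
Reagents that add atoms: none
Why: Proposed new method: anodic one-electron oxidation of the chelated 5-phenol of 5 at BDD in HFIP should give, after loss of a proton, a phenoxyl radical with spin on O5 and on the para carbon C8; C8 then bonds to C8 of a second, unoxidised molecule (its most nucleophilic carbon), and loss of one more electron and two protons with tautomerisation of the bis-dienone restores both phenols while protons are reduced to H2 at the cathode. The closest known reaction type is the anodic dehydrogenative para,para homo-coupling of 2,6-disubstituted phenols to 4,4'-biphenols on BDD in fluorinated alcohols, supported by the oxidative coupling of chelated ortho-hydroxyaryl ketones with iron trichloride (FeCl3); a phenol that is part of a 5-hydroxychromone has not been used in it. No ring is closed and no stereocentre is formed; the new 8,8' axis carries four ortho substituents (O1 and 7-OMe on each half) and arises as the racemate. The step needs C8–C8' coupling in preference to C–O coupling, to attack on ring B and to over-oxidation: C8 is the only C–H of ring A, both ortho positions of the phenol (C6 and C4a) are substituted, O5 is held in the hydrogen bond to the C4 carbonyl and flanked by 6-OMe, and the 4-methoxyphenyl ring B is twisted out of conjugation and harder to oxidise than the tetra-oxygenated ring A. The twisted product cannot flatten to a diphenoquinone, and the charge is limited so that unchanged 5 is recovered instead of 6 being oxidised further.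

**Step 4**
Reactants: 6 5,5'-dihydroxy-6,6',7,7'-tetramethoxy-3,3'-bis(4-methoxyphenyl)-4H,4'H-[8,8'-bichromene]-4,4'-dione
Product: 7 5,5',6,6',7,7'-hexahydroxy-3,3'-bis(4-hydroxyphenyl)-4H,4'H-[8,8'-bichromene]-4,4'-dione
Conditions: BBr3 (15 equiv), CH2Cl2, −78 °C to rt, argon; then MeOH, degassed aq. HCl
Reagents that add atoms: none
Why: Lewis acid cleavage of aryl methyl ethers with excess BBr3 (the standard demethylation of polymethoxyisoflavones) should free the six remaining phenols, and the low temperature with an acidic oxygen-free work-up protects the two pyrogallol rings and avoids acid-induced opening of ring C.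

**Compound list**
1 | 3,4,5-trimethoxyphenol | COc1cc(O)cc(OC)c1OC | starting material
2 | 4-methoxyphenylacetic acid | COc1ccc(CC(=O)O)cc1 | starting material
3 | 1-(6-hydroxy-2,3,4-trimethoxyphenyl)-2-(4-methoxyphenyl)ethan-1-one (deoxybenzoin) | COc1ccc(CC(=O)c2c(O)cc(OC)c(OC)c2OC)cc1 | intermediate
4 | 5,6,7-trimethoxy-3-(4-methoxyphenyl)-4H-chromen-4-one | COc1ccc(cc1)-c1coc2cc(OC)c(OC)c(OC)c2c1=O | intermediate
5 | 5-hydroxy-6,7-dimethoxy-3-(4-methoxyphenyl)-4H-chromen-4-one | COc1ccc(cc1)-c1coc2cc(OC)c(OC)c(O)c2c1=O | intermediate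
6 | 5,5'-dihydroxy-6,6',7,7'-tetramethoxy-3,3'-bis(4-methoxyphenyl)-4H,4'H-[8,8'-bichromene]-4,4'-dione | COc1ccc(cc1)-c1coc2c(-c3c(OC)c(OC)c(O)c4c(=O)c(-c5ccc(OC)cc5)coc34)c(OC)c(OC)c(O)c2c1=O | intermediate
7 | 5,5',6,6',7,7'-hexahydroxy-3,3'-bis(4-hydroxyphenyl)-4H,4'H-[8,8'-bichromene]-4,4'-dione | O=c1c(-c2ccc(O)cc2)coc2c(-c3c(O)c(O)c(O)c4c(=O)c(-c5ccc(O)cc5)coc34)c(O)c(O)c(O)c12 | target

**Summary**
Total step count: 4. Longest linear sequence: 4 steps (1 → 4 → 5 → 6 → 7).

**Steps most likely to fail**

Step 3 (Proposed new method). Ring A of 5 may be too hard to oxidise relative to ring B, so that unselective arene oxidation, coupling through oxygen or further oxidation of the product takes over. The fallback uses known chemistry and sets out from 4. Electrophilic iodination (N-iodosuccinimide, cat. CF3CO2H, MeCN) at C8, the only ring A C–H and far more activated than the ring B positions ortho to 4'-OMe, should give 8-iodo-5,6,7-trimethoxy-3-(4-methoxyphenyl)-4H-chromen-4-one F1. Ullmann homo-coupling of F1 (activated copper bronze, DMF, 150 °C) should give 5,5',6,6',7,7'-hexamethoxy-3,3'-bis(4-methoxyphenyl)-4H,4'H-[8,8'-bichromene]-4,4'-dione F2. BBr3 under the conditions of step 4 then cleaves all eight ethers, and the sequence comes back to the route at 7.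

Step 4. Cleavage of the six ethers in the hindered dimer may stop short, and the two pyrogallol rings may be oxidised during aqueous isolation. The fallback changes the protecting group so that the phenols are freed under neutral conditions; it sets out from 4. BBr3 on the monomer (four ethers) should give 5,6,7-trihydroxy-3-(4-hydroxyphenyl)-4H-chromen-4-one F3. Benzyl bromide with K2CO3 in DMF at rt under argon should alkylate O6, O7 and O4' and leave the chelated 5-OH, giving 6,7-bis(benzyloxy)-3-[4-(benzyloxy)phenyl]-5-hydroxy-4H-chromen-4-one F4. Anodic dimerisation under the conditions of step 3 should give 6,6',7,7'-tetrakis(benzyloxy)-3,3'-bis[4-(benzyloxy)phenyl]-5,5'-dihydroxy-4H,4'H-[8,8'-bichromene]-4,4'-dione F5. Hydrogenolysis (H2, Pd/C, THF/MeOH, rt) followed by filtration under argon comes back to the route at 7.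

Step 1. C-formylation and ring closure of the doubly ortho-substituted ketone may stay incomplete in the one-pot stage, and long heating in BF3·OEt2 may remove the methyl ether ortho to the ketone, which would allow closure through the wrong oxygen. The fallback builds the C3–C1' bond last and sets out from 1. Friedel–Crafts acetylation (AcOH, BF3·OEt2, short heating) should give 1-(6-hydroxy-2,3,4-trimethoxyphenyl)ethan-1-one F6. Condensation with DMF dimethyl acetal (toluene, 90 °C) should give (E)-3-(dimethylamino)-1-(6-hydroxy-2,3,4-trimethoxyphenyl)prop-2-en-1-one F7. I2 in MeOH at rt closes ring C with iodination at C3 to 3-iodo-5,6,7-trimethoxy-4H-chromen-4-one F8. Suzuki–Miyaura coupling with 4-methoxyphenylboronic acid (Pd(PPh3)4, a zerovalent palladium complex, aq. Na2CO3, DME, 80 °C) comes back to the route at 4.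

**Further compounds**
F1 | step 3 | 8-iodo-5,6,7-trimethoxy-3-(4-methoxyphenyl)-4H-chromen-4-one | COc1ccc(cc1)-c1coc2c(I)c(OC)c(OC)c(OC)c2c1=O
F2 | step 3 | 5,5',6,6',7,7'-hexamethoxy-3,3'-bis(4-methoxyphenyl)-4H,4'H-[8,8'-bichromene]-4,4'-dione | COc1ccc(cc1)-c1coc2c(-c3c(OC)c(OC)c(OC)c4c(=O)c(-c5ccc(OC)cc5)coc34)c(OC)c(OC)c(OC)c2c1=O
F3 | step 4 | 5,6,7-trihydroxy-3-(4-hydroxyphenyl)-4H-chromen-4-one | O=c1c(-c2ccc(O)cc2)coc2cc(O)c(O)c(O)c12
F4 | step 4 | 6,7-bis(benzyloxy)-3-[4-(benzyloxy)phenyl]-5-hydroxy-4H-chromen-4-one | O=c1c(-c2ccc(OCc3ccccc3)cc2)coc2cc(OCc3ccccc3)c(OCc3ccccc3)c(O)c12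
F5 | step 4 | 6,6',7,7'-tetrakis(benzyloxy)-3,3'-bis[4-(benzyloxy)phenyl]-5,5'-dihydroxy-4H,4'H-[8,8'-bichromene]-4,4'-dione | O=c1c(-c2ccc(OCc3ccccc3)cc2)coc2c(-c3c(OCc4ccccc4)c(OCc4ccccc4)c(O)c4c(=O)c(-c5ccc(OCc6ccccc6)cc5)coc34)c(OCc3ccccc3)c(OCc3ccccc3)c(O)c12
F6 | step 1 | 1-(6-hydroxy-2,3,4-trimethoxyphenyl)ethan-1-one | CC(=O)c1c(O)cc(OC)c(OC)c1OC
F7 | step 1 | (E)-3-(dimethylamino)-1-(6-hydroxy-2,3,4-trimethoxyphenyl)prop-2-en-1-one | CN(C)/C=C/C(=O)c1c(O)cc(OC)c(OC)c1OC
F8 | step 1 | 3-iodo-5,6,7-trimethoxy-4H-chromen-4-one | COc1cc2occ(I)c(=O)c2c(OC)c1OC
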